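Everything rests on disconnecting the C3–C4 bond of the pyranone ring C. Both carbons sit at the carbonyl oxidation level and are electrophiles, so C4 is carried as an aroylsilane on ring A and C3 as an aldehyde whose neighbour C2 holds a labile hydrogen (benzylic, next to the ether oxygen O1 and to the formyl group). A chiral lithium phosphite reverses the polarity of C4 through a Brook rearrangement; in one operation the C3–C4 bond forms, ring C closes and C2 and C3 are set while the C2 epimers interconvert. The precursor is a racemic 2-aryloxy-2-arylacetaldehyde: ring A bears the triethylsilyl ketone, two MOM ethers and the C8 prenyl group, ring B its methoxy and prenyl groups.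

Key step: step 14

Abbreviations: MOM = methoxymethyl; prenyl = 3-methylbut-2-en-1-yl.

The enantiomer of the phosphite in step 14 is chosen to favour the (2R,3R) product.

Remark on design: ring B is joined as an α-bromo arylacetate at the salicylaldehyde stage, because a 1-aryl-2-oxyethyl bromide would ionise or eliminate. The ester is reduced later. The ring A prenyl group is placed by Claisen rearrangement and cross-metathesis, so its position is fixed by connectivity. The aldehyde of the precursor is released last because its C2–H is labile. Every compound before step 14 that carries C2 is racemic. Acylsilanes 17 and 18 are kept from light.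

Step 1
Reactants: 1 2,4,6-trihydroxybenzaldehyde
Product: 2 2-hydroxy-4,6-bis(methoxymethoxy)benzaldehyde
Conditions: MOMCl (2.2 equiv), i-Pr2NEt, CH2Cl2, 0 °C to rt
Reagents that add atoms: chloromethyl methyl ether, COCCl
Why: Williamson-type MOM ether formation should take the 4-OH and one ortho OH, while the other ortho OH stays free because it is held in the hydrogen bond to the formyl oxygen.

Step 2
Reactants: 2 2-hydroxy-4,6-bis(methoxymethoxy)benzaldehyde
Product: 3 2-(allyloxy)-4,6-bis(methoxymethoxy)benzaldehyde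
Conditions: allyl bromide, K2CO3, DMF, 50 °C
Reagents that add atoms: allyl bromide, C=CCBr
Why: Williamson O-allylation of the chelated phenol puts the allyl group on the oxygen that later becomes O1.

Step 3
Reactants: 3 2-(allyloxy)-4,6-bis(methoxymethoxy)benzaldehyde
Product: 4 3-allyl-2-hydroxy-4,6-bis(methoxymethoxy)benzaldehyde
Conditions: PhNEt2, 190 °C
Reagents that add atoms: none
Why: The aromatic Claisen rearrangement should deliver the allyl group to the only free ortho carbon (the future C8) and return the phenol, so the substitution pattern of ring A follows from connectivity.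

Step 4
Reactants: 4 3-allyl-2-hydroxy-4,6-bis(methoxymethoxy)benzaldehyde
Product: 5 2-hydroxy-4,6-bis(methoxymethoxy)-3-prenylbenzaldehyde
Conditions: 2-methyl-2-butene (excess), second-generation Grubbs catalyst RuCl2(H2IMes)(PCy3)(=CHPh) (3 mol %), CH2Cl2, 40 °C
Reagents that add atoms: 2-methyl-2-butene, CC=C(C)C
Why: Olefin cross-metathesis of the terminal allyl alkene with excess 2-methyl-2-butene is the standard conversion of an ortho-allyl phenol into a prenyl phenol, and propene leaves.

Step 5
Reactants: 6 2-(3-bromo-4-methoxyphenyl)acetic acid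
Product: 7 methyl 2-(3-bromo-4-methoxyphenyl)acetate
Conditions: MeOH, H2SO4 (cat.), reflux
Reagents that add atoms: methanol, CO
Why: Fischer esterification gives the ester needed for the later enolate chemistry.

Step 6
Reactants: 7 methyl 2-(3-bromo-4-methoxyphenyl)acetate
Product: 8 methyl 2-(4-methoxy-3-prenylphenyl)acetate
Conditions: prenyl bromide, Zn, LiCl, THF, 0 °C; then 7, Pd(OAc)2 (2 mol %), CPhos (4 mol %), THF, rt
Reagents that add atoms: prenylzinc bromide, CC(C)=CC[Zn]Br (made in the flask from prenyl bromide, CC(C)=CCBr, and Zn)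
Why: Negishi cross-coupling with the CPhos ligand is known to join prenylzinc halides at their primary terminus, so the linear prenyl arene should form and the ester tolerates the organozinc.

Step 7
Reactants: 8 methyl 2-(4-methoxy-3-prenylphenyl)acetate
Product: 10 methyl 2-bromo-2-(4-methoxy-3-prenylphenyl)acetate (racemic), via lithium enolate 9 (not isolated)
Conditions: LiN(SiMe3)2, THF, −78 °C; then added to NBS, THF, −78 °C
Reagents that add atoms: N-bromosuccinimide, O=C1CCC(=O)N1Br
Why: Electrophilic α-bromination of the ester enolate, run by inverse addition at low temperature, should stop at the monobromide and spare the prenyl alkene because no radical chain is involved.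

Step 8
Reactants: 5 2-hydroxy-4,6-bis(methoxymethoxy)-3-prenylbenzaldehyde; 10 methyl 2-bromo-2-(4-methoxy-3-prenylphenyl)acetate
Product: 11 methyl 2-[2-formyl-3,5-bis(methoxymethoxy)-6-prenylphenoxy]-2-(4-methoxy-3-prenylphenyl)acetate (racemic)
Conditions: K2CO3, DMF, rt
Reagents that add atoms: none
Why: Williamson SN2 O-alkylation of a salicylaldehyde phenoxide by an activated α-bromo arylacetate is the well-known first stage of 2-arylbenzofuran syntheses, and mild base at room temperature should avoid aldol closure onto the formyl group; this forms the O1–C2 bond with C2 racemic.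

Step 9
Reactants: 11 methyl 2-[2-formyl-3,5-bis(methoxymethoxy)-6-prenylphenoxy]-2-(4-methoxy-3-prenylphenyl)acetate
Product: 12 methyl 2-[2-(1,3-dithian-2-yl)-3,5-bis(methoxymethoxy)-6-prenylphenoxy]-2-(4-methoxy-3-prenylphenyl)acetate (racemic)
Conditions: HS(CH2)3SH, Sc(OTf)3 (5 mol %), CH2Cl2, 0 °C
Reagents that add atoms: 1,3-propanedithiol, SCCCS
Why: Lewis-acid-catalysed dithioacetalisation should need only a mild catalyst at 0 °C because the three oxygen donors of ring A make the hemithioacetal ionise easily, which spares the MOM ethers and the prenyl groups.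

Step 10
Reactants: 12 methyl 2-[2-(1,3-dithian-2-yl)-3,5-bis(methoxymethoxy)-6-prenylphenoxy]-2-(4-methoxy-3-prenylphenyl)acetate
Product: 13 2-[2-(1,3-dithian-2-yl)-3,5-bis(methoxymethoxy)-6-prenylphenoxy]-2-(4-methoxy-3-prenylphenyl)ethanol (racemic)
Conditions: LiAlH4, THF, 0 °C
Reagents that add atoms: none
Why: Hydride reduction of the ester gives the primary alcohol that will become the C3 aldehyde; dithiane, MOM ethers and alkenes are inert.

Step 11
Reactants: 13 2-[2-(1,3-dithian-2-yl)-3,5-bis(methoxymethoxy)-6-prenylphenoxy]-2-(4-methoxy-3-prenylphenyl)ethanol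
Product: 16 2-[3,5-bis(methoxymethoxy)-6-prenyl-2-(2-triethylsilyl-1,3-dithian-2-yl)phenoxy]-2-(4-methoxy-3-prenylphenyl)ethanol (racemic), via dilithio dianion 14 (not isolated), via bis-silyl ether 15 (not isolated)
Conditions: n-BuLi (2.2 equiv), THF, −78 to −30 °C; Et3SiCl (2.5 equiv), −78 °C to rt; then PPTS, MeOH, rt
Reagents that add atoms: chlorotriethylsilane, CC[Si](Cl)(CC)CC
Why: Corey–Seebach metalation of the 2-aryl-1,3-dithiane followed by C-silylation is the classical dithiane entry to acylsilanes, and the primary silyl ether formed at the same time is removed by mild acid methanolysis that leaves the C–Si bond and the MOM ethers.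

Step 12
Reactants: 16 2-[3,5-bis(methoxymethoxy)-6-prenyl-2-(2-triethylsilyl-1,3-dithian-2-yl)phenoxy]-2-(4-methoxy-3-prenylphenyl)ethanol
Product: 17 {2-[2-hydroxy-1-(4-methoxy-3-prenylphenyl)ethoxy]-4,6-bis(methoxymethoxy)-3-prenylphenyl}(triethylsilyl)methanone (racemic)
Conditions: MeI, CaCO3, MeCN/H2O (9:1), 45 °C, dark
Reagents that add atoms: water, O
Why: Alkylative dithiane hydrolysis (S-methylation, then hydrolysis of the sulfonium salt) should release the aroylsilane without any oxidant, halogen electrophile or mercury salt that could attack the prenyl groups or the electron-rich rings.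

Step 13
Reactants: 17 {2-[2-hydroxy-1-(4-methoxy-3-prenylphenyl)ethoxy]-4,6-bis(methoxymethoxy)-3-prenylphenyl}(triethylsilyl)methanone
Product: 18 2-[3,5-bis(methoxymethoxy)-6-prenyl-2-(triethylsilylcarbonyl)phenoxy]-2-(4-methoxy-3-prenylphenyl)acetaldehyde (racemic, C2 labile)
Conditions: Dess–Martin periodinane, NaHCO3, CH2Cl2, 0 °C to rt; used crude
Reagents that add atoms: none
Why: Dess–Martin oxidation converts the primary alcohol into the aldehyde under buffered, non-basic conditions that leave the acylsilane alone, and the enolisable product is taken on at once.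

Step 14
Reactants: 18 2-[3,5-bis(methoxymethoxy)-6-prenyl-2-(triethylsilylcarbonyl)phenoxy]-2-(4-methoxy-3-prenylphenyl)acetaldehyde
Product: 19 (2R,3R)-2-(4-methoxy-3-prenylphenyl)-5,7-bis(methoxymethoxy)-8-prenyl-3-(triethylsilyloxy)chroman-4-one
Conditions: cyclic hydrogen phosphite of trans-2,2-dimethyl-α,α,α′,α′-tetrakis(2-fluorophenyl)-1,3-dioxolane-4,5-dimethanol (20 mol %, enantiomer giving 2R,3R), n-BuLi (20 mol %), THF, −30 °C to rt; then pH 7 buffer
Reagents that add atoms: none
Why: Proposed new method: the lithium phosphite adds to the C4 acylsilane carbonyl, a 1,2-Brook shift moves Et3Si from C4 to oxygen and leaves an α-silyloxy phosphonate carbanion at C4, this carbanion attacks the C3 formyl carbon, the silyl group passes from the C4 oxygen to the new C3 alkoxide, and loss of the phosphite restores the C4 ketone and the catalyst. The closest known reaction type is the intermolecular metallophosphite-catalysed enantioselective cross silyl benzoin of acylsilanes with aldehydes; new here are the ring-closing mode and the dynamic kinetic resolution of an epimerisable α-stereogenic aldehyde. Ring C closes in the 6-exo-trig mode, the C4 carbanion attacking the C3 carbonyl whose oxygen stays outside the ring. C3 is controlled by the chiral TADDOL-derived phosphonate carried on C4, which decides the face of the formyl group that is attacked, and C2 is controlled by selection of one of the two interconverting C2 epimers (exchange through the enolate, C2–H being benzylic and α to both O1 and CHO), the favoured chair-like transition state placing the ring B aryl at C2 and the C3 oxygen both equatorial, hence trans. The step needs chemoselectivity (only C4 may become the nucleophile), which silicon secures because only the acylsilane can undergo the Brook shift, and it needs epimerisation faster than closure, which the high acidity of the C2–H should secure. The main hazards are protonation of the C4 carbanion by that same C2–H and base-induced epimerisation of the product at C3, so the reaction is quenched at neutral pH as soon as 18 is consumed.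

Step 15
Reactants: 19 (2R,3R)-2-(4-methoxy-3-prenylphenyl)-5,7-bis(methoxymethoxy)-8-prenyl-3-(triethylsilyloxy)chroman-4-one
Product: 20 (2R,3R)-3,5,7-trihydroxy-2-(4-methoxy-3-prenylphenyl)-8-prenylchroman-4-one (CNP0233452.1)
Conditions: HCl (3 M aq.), MeOH, 40 °C
Reagents that add atoms: none
Why: Acid-catalysed acetal exchange removes both MOM ethers and solvolysis cleaves the triethylsilyl ether, the usual end-game for prenylated flavonoids; dilute acid should not epimerise C2 or C3 and is mild enough to avoid addition of the 7-OH to the 8-prenyl group.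

Compound list
1 | 2,4,6-trihydroxybenzaldehyde | O=Cc1c(O)cc(O)cc1O | starting material
2 | 2-hydroxy-4,6-bis(methoxymethoxy)benzaldehyde | O=Cc1c(O)cc(OCOC)cc1OCOC | intermediate
3 | 2-(allyloxy)-4,6-bis(methoxymethoxy)benzaldehyde | O=Cc1c(OCC=C)cc(OCOC)cc1OCOC | intermediate
4 | 3-allyl-2-hydroxy-4,6-bis(methoxymethoxy)benzaldehyde | O=Cc1c(O)c(CC=C)c(OCOC)cc1OCOC | intermediate
5 | 2-hydroxy-4,6-bis(methoxymethoxy)-3-(3-methylbut-2-enyl)benzaldehyde | O=Cc1c(O)c(CC=C(C)C)c(OCOC)cc1OCOC | intermediate
6 | 2-(3-bromo-4-methoxyphenyl)acetic acid | COc1ccc(CC(=O)O)cc1Br | starting material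
7 | methyl 2-(3-bromo-4-methoxyphenyl)acetate | COC(=O)Cc1ccc(OC)c(Br)c1 | intermediate
8 | methyl 2-[4-methoxy-3-(3-methylbut-2-enyl)phenyl]acetate | COC(=O)Cc1ccc(OC)c(CC=C(C)C)c1 | intermediate
9 | lithium enolate of 8 (lithium 1-methoxy-2-[4-methoxy-3-(3-methylbut-2-enyl)phenyl]ethenolate) | COC(O[Li])=Cc1ccc(OC)c(CC=C(C)C)c1 | intermediate (not isolated)
10 | methyl 2-bromo-2-[4-methoxy-3-(3-methylbut-2-enyl)phenyl]acetate, racemic | COC(=O)C(Br)c1ccc(OC)c(CC=C(C)C)c1 | intermediate
11 | methyl 2-[2-formyl-3,5-bis(methoxymethoxy)-6-(3-methylbut-2-enyl)phenoxy]-2-[4-methoxy-3-(3-methylbut-2-enyl)phenyl]acetate, racemic | COC(=O)C(Oc1c(CC=C(C)C)c(OCOC)cc(OCOC)c1C=O)c1ccc(OC)c(CC=C(C)C)c1 | intermediate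
12 | methyl 2-[2-(1,3-dithian-2-yl)-3,5-bis(methoxymethoxy)-6-(3-methylbut-2-enyl)phenoxy]-2-[4-methoxy-3-(3-methylbut-2-enyl)phenyl]acetate, racemic | COC(=O)C(Oc1c(CC=C(C)C)c(OCOC)cc(OCOC)c1C1SCCCS1)c1ccc(OC)c(CC=C(C)C)c1 | intermediate
13 | 2-[2-(1,3-dithian-2-yl)-3,5-bis(methoxymethoxy)-6-(3-methylbut-2-enyl)phenoxy]-2-[4-methoxy-3-(3-methylbut-2-enyl)phenyl]ethanol, racemic | OCC(Oc1c(CC=C(C)C)c(OCOC)cc(OCOC)c1C1SCCCS1)c1ccc(OC)c(CC=C(C)C)c1 | intermediate
14 | dilithio derivative of 13 (lithium alkoxide, lithium at C2 of the dithiane) | [Li]OCC(Oc1c(CC=C(C)C)c(OCOC)cc(OCOC)c1C1([Li])SCCCS1)c1ccc(OC)c(CC=C(C)C)c1 | intermediate (not isolated)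
15 | triethylsilyl ether of 16 (O–SiEt3 on the primary alcohol, C–SiEt3 on C2 of the dithiane) | CC[Si](CC)(CC)OCC(Oc1c(CC=C(C)C)c(OCOC)cc(OCOC)c1C1([Si](CC)(CC)CC)SCCCS1)c1ccc(OC)c(CC=C(C)C)c1 | intermediate (not isolated)
16 | 2-[3,5-bis(methoxymethoxy)-6-(3-methylbut-2-enyl)-2-(2-triethylsilyl-1,3-dithian-2-yl)phenoxy]-2-[4-methoxy-3-(3-methylbut-2-enyl)phenyl]ethanol, racemic | OCC(Oc1c(CC=C(C)C)c(OCOC)cc(OCOC)c1C1([Si](CC)(CC)CC)SCCCS1)c1ccc(OC)c(CC=C(C)C)c1 | intermediate
17 | {2-[2-hydroxy-1-[4-methoxy-3-(3-methylbut-2-enyl)phenyl]ethoxy]-4,6-bis(methoxymethoxy)-3-(3-methylbut-2-enyl)phenyl}(triethylsilyl)methanone, racemic | OCC(Oc1c(CC=C(C)C)c(OCOC)cc(OCOC)c1C(=O)[Si](CC)(CC)CC)c1ccc(OC)c(CC=C(C)C)c1 | intermediate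
18 | 2-[3,5-bis(methoxymethoxy)-6-(3-methylbut-2-enyl)-2-(triethylsilylcarbonyl)phenoxy]-2-[4-methoxy-3-(3-methylbut-2-enyl)phenyl]acetaldehyde, racemic | COc1ccc(C(C=O)Oc2c(CC=C(C)C)c(OCOC)cc(OCOC)c2C(=O)[Si](CC)(CC)CC)cc1CC=C(C)C | intermediate
19 | (2R,3R)-2-[4-methoxy-3-(3-methylbut-2-enyl)phenyl]-5,7-bis(methoxymethoxy)-8-(3-methylbut-2-enyl)-3-(triethylsilyloxy)chroman-4-one | COc1ccc([C@H]2Oc3c(CC=C(C)C)c(OCOC)cc(OCOC)c3C(=O)[C@@H]2O[Si](CC)(CC)CC)cc1CC=C(C)C | intermediate
20 | (2R,3R)-3,5,7-trihydroxy-2-[4-methoxy-3-(3-methylbut-2-enyl)phenyl]-8-(3-methylbut-2-enyl)chroman-4-one | COc1ccc([C@H]2Oc3c(CC=C(C)C)c(O)cc(O)c3C(=O)[C@@H]2O)cc1CC=C(C)C | target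

Total step count: 15.
Longest linear sequence: 12 steps (steps 1 to 4 and 8 to 15, from 1).

Steps most likely to fail

1. Step 14 (bears the label). What may go wrong: the C4 carbanion is protonated by the acidic C2–H of the aldehyde before it closes the ring, the phosphite adds too slowly to the crowded, electron-rich aroylsilane, or the catalyst discriminates poorly between the two C2 epimers. The fallback uses known chemistry (asymmetric epoxidation of a chalcone, then ring closure of the epoxide by the phenol) and sets out from 5.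
   - MeMgBr (2.2 equiv, THF) should give 1-[2-hydroxy-4,6-bis(methoxymethoxy)-3-prenylphenyl]ethanol F1, which MnO2 oxidises to 1-[2-hydroxy-4,6-bis(methoxymethoxy)-3-prenylphenyl]ethanone F2.
   - Allyl bromide and K2CO3 give 1-[2-(allyloxy)-4,6-bis(methoxymethoxy)-3-prenylphenyl]ethanone F3.
   - Purchased 3-bromo-4-methoxybenzaldehyde is coupled with tributyl(3-methylbut-2-enyl)stannane (Pd(PPh3)4, DMF, Stille coupling) to give 4-methoxy-3-prenylbenzaldehyde F4.
   - Claisen–Schmidt condensation of F3 with F4 (KOH, EtOH) gives (E)-1-[2-(allyloxy)-4,6-bis(methoxymethoxy)-3-prenylphenyl]-3-(4-methoxy-3-prenylphenyl)prop-2-en-1-one F5.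
   - Juliá–Colonna epoxidation (poly-L-leucine, urea–H2O2, DBU, THF), whose nucleophilic oxidant leaves the prenyl alkenes alone, gives [2-(allyloxy)-4,6-bis(methoxymethoxy)-3-prenylphenyl][(2R,3S)-3-(4-methoxy-3-prenylphenyl)oxiran-2-yl]methanone F6.
   - Pd(PPh3)4 and morpholine remove the allyl group. The freed phenol, the only one available, opens the epoxide at the benzylic carbon with inversion to give (2R,3R)-3-hydroxy-2-(4-methoxy-3-prenylphenyl)-5,7-bis(methoxymethoxy)-8-prenylchroman-4-one F7.
   - HCl in MeOH as in step 15 gives 20, where the route is rejoined.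

2. Step 11. What may go wrong: metalation goes astray (the ring A C6–H between the two MOM ethers and the benzylic CH2 of the prenyl groups compete with the dithiane C–H), or C-silylation of the crowded dithianyl anion beside the bulky ether side chain stalls. The fallback introduces silicon on a smaller substrate, before the two halves are joined, and sets out from 5.
   - Dithioacetalisation as in step 9 gives 2-(1,3-dithian-2-yl)-3,5-bis(methoxymethoxy)-6-prenylphenol F8.
   - n-BuLi (2.2 equiv) then Et3SiCl (2.5 equiv) give triethyl{2-[3,5-bis(methoxymethoxy)-6-prenyl-2-(triethylsilyloxy)phenyl]-1,3-dithian-2-yl}silane F9.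
   - K2CO3 in MeOH cleaves the aryl silyl ether to 3,5-bis(methoxymethoxy)-6-prenyl-2-(2-triethylsilyl-1,3-dithian-2-yl)phenol F10.
   - O-Alkylation with bromide 10 (Cs2CO3, DMF) gives methyl 2-[3,5-bis(methoxymethoxy)-6-prenyl-2-(2-triethylsilyl-1,3-dithian-2-yl)phenoxy]-2-(4-methoxy-3-prenylphenyl)acetate F11.
   - LiAlH4 reduction gives 16, where the route is rejoined.

3. Step 12. What may go wrong: S-methylation at the crowded C4 dithiane is too slow, and more forcing electrophilic or oxidative unmasking would add to the prenyl alkenes, attack the electron-rich rings or cleave the C–Si bond. The fallback uses no dithiane; the acylsilane comes from oxidation of an α-hydroxysilane. It sets out from 11 and bypasses steps 9 to 13.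
   - 4,4,5,5-Tetramethyl-2-(triethylsilyl)-1,3,2-dioxaborolane F12 is made from Et3SiH and B2pin2 with [Ir(OMe)(cod)]2 and 4,4′-di-tert-butyl-2,2′-bipyridine.
   - Copper-catalysed 1,2-addition of its silyl group to the formyl carbon (CuCl, NaOt-Bu, 1,3-bis(2,6-diisopropylphenyl)imidazolium chloride, THF) gives methyl 2-{2-[hydroxy(triethylsilyl)methyl]-3,5-bis(methoxymethoxy)-6-prenylphenoxy}-2-(4-methoxy-3-prenylphenyl)acetate F13.
   - LiBH4 reduces the ester to 2-{2-[hydroxy(triethylsilyl)methyl]-3,5-bis(methoxymethoxy)-6-prenylphenoxy}-2-(4-methoxy-3-prenylphenyl)ethanol F14.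
   - Swern oxidation of both carbinols gives 18, where the route is rejoined.

Further compounds
F1 | step 14 | 1-[2-hydroxy-4,6-bis(methoxymethoxy)-3-(3-methylbut-2-enyl)phenyl]ethanol | CC(O)c1c(O)c(CC=C(C)C)c(OCOC)cc1OCOC
F2 | step 14 | 1-[2-hydroxy-4,6-bis(methoxymethoxy)-3-(3-methylbut-2-enyl)phenyl]ethanone | CC(=O)c1c(O)c(CC=C(C)C)c(OCOC)cc1OCOC
F3 | step 14 | 1-[2-(allyloxy)-4,6-bis(methoxymethoxy)-3-(3-methylbut-2-enyl)phenyl]ethanone | CC(=O)c1c(OCC=C)c(CC=C(C)C)c(OCOC)cc1OCOC
F4 | step 14 | 4-methoxy-3-(3-methylbut-2-enyl)benzaldehyde | COc1ccc(C=O)cc1CC=C(C)C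
F5 | step 14 | (E)-1-[2-(allyloxy)-4,6-bis(methoxymethoxy)-3-(3-methylbut-2-enyl)phenyl]-3-[4-methoxy-3-(3-methylbut-2-enyl)phenyl]prop-2-en-1-one | COc1ccc(/C=C/C(=O)c2c(OCC=C)c(CC=C(C)C)c(OCOC)cc2OCOC)cc1CC=C(C)C
F6 | step 14 | [2-(allyloxy)-4,6-bis(methoxymethoxy)-3-(3-methylbut-2-enyl)phenyl][(2R,3S)-3-[4-methoxy-3-(3-methylbut-2-enyl)phenyl]oxiran-2-yl]methanone | O=C(c1c(OCC=C)c(CC=C(C)C)c(OCOC)cc1OCOC)[C@@H]1O[C@H]1c1ccc(OC)c(CC=C(C)C)c1
F7 | step 14 | (2R,3R)-3-hydroxy-2-[4-methoxy-3-(3-methylbut-2-enyl)phenyl]-5,7-bis(methoxymethoxy)-8-(3-methylbut-2-enyl)chroman-4-one | COc1ccc([C@H]2Oc3c(CC=C(C)C)c(OCOC)cc(OCOC)c3C(=O)[C@@H]2O)cc1CC=C(C)C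
F8 | step 11 | 2-(1,3-dithian-2-yl)-3,5-bis(methoxymethoxy)-6-(3-methylbut-2-enyl)phenol | Oc1c(CC=C(C)C)c(OCOC)cc(OCOC)c1C1SCCCS1
F9 | step 11 | triethyl{2-[3,5-bis(methoxymethoxy)-6-(3-methylbut-2-enyl)-2-(triethylsilyloxy)phenyl]-1,3-dithian-2-yl}silane | CC[Si](CC)(CC)Oc1c(CC=C(C)C)c(OCOC)cc(OCOC)c1C1([Si](CC)(CC)CC)SCCCS1
F10 | step 11 | 3,5-bis(methoxymethoxy)-6-(3-methylbut-2-enyl)-2-(2-triethylsilyl-1,3-dithian-2-yl)phenol | Oc1c(CC=C(C)C)c(OCOC)cc(OCOC)c1C1([Si](CC)(CC)CC)SCCCS1
F11 | step 11 | methyl 2-[3,5-bis(methoxymethoxy)-6-(3-methylbut-2-enyl)-2-(2-triethylsilyl-1,3-dithian-2-yl)phenoxy]-2-[4-methoxy-3-(3-methylbut-2-enyl)phenyl]acetate, racemic | COC(=O)C(Oc1c(CC=C(C)C)c(OCOC)cc(OCOC)c1C1([Si](CC)(CC)CC)SCCCS1)c1ccc(OC)c(CC=C(C)C)c1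
F12 | step 12 | 4,4,5,5-tetramethyl-2-(triethylsilyl)-1,3,2-dioxaborolane | CC[Si](CC)(CC)B1OC(C)(C)C(C)(C)O1
F13 | step 12 | methyl 2-{2-[hydroxy(triethylsilyl)methyl]-3,5-bis(methoxymethoxy)-6-(3-methylbut-2-enyl)phenoxy}-2-[4-methoxy-3-(3-methylbut-2-enyl)phenyl]acetate, mixture of diastereomers | COC(=O)C(Oc1c(CC=C(C)C)c(OCOC)cc(OCOC)c1C(O)[Si](CC)(CC)CC)c1ccc(OC)c(CC=C(C)C)c1
F14 | step 12 | 2-{2-[hydroxy(triethylsilyl)methyl]-3,5-bis(methoxymethoxy)-6-(3-methylbut-2-enyl)phenoxy}-2-[4-methoxy-3-(3-methylbut-2-enyl)phenyl]ethanol, mixture of diastereomers | OCC(Oc1c(CC=C(C)C)c(OCOC)cc(OCOC)c1C(O)[Si](CC)(CC)CC)c1ccc(OC)c(CC=C(C)C)c1
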